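(The earlier runs and the new flask come from a simulation for substances that don't exist; scatter was added.)

3.65 h is my reading of τ, the consumption half-life: the time in which the two substrates together would halve at the pace of the last stretch of Sunday's run.

| setting | Sunday's | Friday's | flask |
|---|---|---|---|
| left-handed substrate | 0.30 M | 0.20 M | 0.30 M |
| right-handed substrate | 0.30 M | 0.20 M | 0.30 M |
| solid reagent | 0.75 M | 0.75 M | 0.750 M |
| precatalyst | 2.7 mM | 2.7 mM | 2.7 mM |
| added ligand | 4.3 mM | 4.3 mM | 4.3 mM |
| remark | the very flask that is asked about, followed so far | run made earlier |  |
| time |  |  | 1.0 h |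

| run | time / min | left-handed substrate / % | right-handed substrate / % |
|---|---|---|---|
| Sunday's | 2.50 | 50.0 | 50.1 |
| Sunday's | 5.00 | 50.1 | 49.9 |
| Sunday's | 8.00 | 49.5 | 49.6 |
| Sunday's | 15.0 | 49.3 | 49.9 |
| Sunday's | 30.0 | 46.9 | 47.7 |
| Friday's | 2.00 | 49.8 | 50.1 |
| Friday's | 4.00 | 49.5 | 49.4 |
| Friday's | 6.00 | 50.3 | 49.9 |
| Friday's | 12.0 | 49.7 | 49.4 |
| Friday's | 25.0 | 47.3 | 48.8 |

(each reading ± 0.3 percentage points)

- part of the left-handed substrate and right-handed substrate charged together that has reacted at 1.0 h
- excess of left-handed product over right-handed product in the product at 1.0 h
- excess of right-handed substrate over left-handed substrate among what is left of the two at 1.0 h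

- catalyst is single-handed; left-handed substrate and right-handed substrate are mirror images of each other, charged as a racemate, each of them at the stated concentration
- solid, in amounts per volume of the solution: solid reagent
- at the start none of the solid reagent is in solution
- an excess is below zero if the other one leads

In Sunday's flask I hold two times against each other: τ, and the 0.500 h still to run after the last reading. I give the slow start no time of its own: it already lies inside that last reading of 94.6 % substrate. Friday's run, at a lower charge, had lost 3.90 % of its charge by 25.0 min, so I reckon in proportions. The time left is shorter than τ, a ratio of 0.137. If the pace holds, I commit to c = 14.0 %. The reading carries a scatter of 0.3 percentage points per point, so this is rough.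

The forecast gives c = 17 % (12 % to 26 %), above my figure, with eP = 22 % and eS = 4.5 %. Its ground is “the reaction is roughly first order in substrate”.

Sunday's flask gives c = 12.5 %, eP = 23.8 % and eS = 1.58 %, and the forecast held on each.

    partner + catalyst + left-handed substrate → catalyst + left-handed product (k = 53.0 /M²/min)
    partner + catalyst + right-handed substrate → catalyst + right-handed product (k = 32.0 /M²/min)
    left-handed substrate ⇌ right-handed substrate (k = 0.0170 /min)
    precatalyst ⇌ catalyst (K = 1.10, k = 0.0940 /min)
    solid reagent ⇌ partner, rate k5*(cs5 - [partner]) while solid is left; crystals form when [partner] > cs5 (solubility = 0.170 M, k = 0.0500 /min)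
    catalyst + added ligand ⇌ idle complex (K = 1500 /M, k = 43.0 /M/min)

Against my reading τ, the relaxation half-life of the two substrates by their interconversion alone, both ways together, 0.340 h, is shorter by a factor of 10.7, and at 1.00 h left-handed substrate stands at 43.1 % and right-handed substrate at 44.5 % in Sunday's flask. The neighbour flask with 0.0011 M of added ligand reaches c = 21.1 % and eS = 2.89 %; its half-life averaged over the hour is 2.92 h, still 8.59 times that relaxation half-life.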